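**Retrosynthetic overview**

1. Sarmentosumin A ⇐ hexa-O-benzyl flavanone 24 (global hydrogenolysis) ⇐ spiro dithioketal 23 (unmasking of the C4 ketone).
2. Ring C is cut across C3–C4 and O1–C8a: a [3+3] union of the lithiated aryl dithiane from 19 (C4 as an acyl anion on C4a, fluorine on C8a) with (R)-styrene oxide, which brings O1–C2(Ph)–C3 and the stereocentre.
3. Enabling feature: in ring C the carbonyl carbon C4 and the ether oxygen O1 sit on the adjacent ring-A carbons C4a and C8a, and the other three ring-C atoms (O1, C2, C3) form a 1,2-oxygenated two-carbon unit, that is an epoxide. C8a is meta to both ring-A oxygens (C5, C7), so a fluoride there can be displaced by the alkoxide.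
4. Arene 19 ⇐ 5-fluororesorcinol: dibromination at the two equivalent carbons next to fluorine, iodination between the two benzyloxy groups, Negishi benzylation at C–I (C6 arm), Br/Li exchange and formylation (C4), dithiane, then Negishi benzylation at C–Br (C8 arm) with the three-arene chloride 8, itself made by two iterative benzyl–aryl Suzuki couplings.
5. Ring order: ring A, ring B (the 2-phenyl group) and the four side-chain arenes are bought; ring C is the only ring formed, and it is closed in the key step.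

Key step: step 14

Remark on names: flavanone numbering (O1, C2, C3, C4, C4a, C5–C8, C8a) is used for ring positions. BOB = 2-(benzyloxy)benzyl. TRI = 2-(benzyloxy)-5-{2-(benzyloxy)-5-[2-(benzyloxy)benzyl]benzyl}benzyl, the protected three-arene arm.
Assumption: all six phenols are carried as benzyl ethers, so that the last step is a neutral hydrogenolysis that cannot open ring C by base.

**Route**

Step 1
Reactants: 1 2-(benzyloxy)-5-bromobenzaldehyde
Product: 2 [2-(benzyloxy)-5-bromophenyl]methanol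
Conditions: NaBH4, MeOH/THF, 0 °C
Reagents that add atoms: none
Why: Hydride reduction of the aryl aldehyde by NaBH4 should be chemoselective, leaving the aryl bromide and the benzyl ether untouched.

Step 2
Reactants: 2 [2-(benzyloxy)-5-bromophenyl]methanol
Product: 3 [2-(benzyloxy)-5-(4,4,5,5-tetramethyl-1,3,2-dioxaborolan-2-yl)phenyl]methanol
Conditions: B2pin2, PdCl2(dppf) (3 mol %), KOAc, 1,4-dioxane, 90 °C
Reagents that add atoms: bis(pinacolato)diboron, CC1(C)OB(OC1(C)C)B1OC(C)(C)C(C)(C)O1
Why: Miyaura borylation (oxidative addition of zerovalent palladium into C–Br, acetate-assisted transmetalation with the diboron) tolerates the free benzylic alcohol and should give the bifunctional unit used twice in the chain assembly.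

Step 3
Reactants: 3 [2-(benzyloxy)-5-(4,4,5,5-tetramethyl-1,3,2-dioxaborolan-2-yl)phenyl]methanol, 4 2-(benzyloxy)benzyl chloride
Product: 5 {2-(benzyloxy)-5-[2-(benzyloxy)benzyl]phenyl}methanol
Conditions: Pd(OAc)2 (2 mol %), SPhos (4 mol %), K3PO4, toluene/H2O, 80 °C
Reagents that add atoms: none
Why: Suzuki–Miyaura coupling of a benzylic chloride (no β-hydrogen) with an aryl pinacol boronate should give the first diarylmethane link, fixed para to the benzyloxy group by the position of boron.

Step 4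
Reactants: 5 {2-(benzyloxy)-5-[2-(benzyloxy)benzyl]phenyl}methanol
Product: 6 1-(benzyloxy)-4-[2-(benzyloxy)benzyl]-2-(chloromethyl)benzene
Conditions: SOCl2, DMF (cat.), CH2Cl2, 0 °C
Reagents that add atoms: thionyl chloride, O=S(Cl)Cl
Why: Deoxychlorination of the benzylic alcohol through its chlorosulfite should proceed cold, without a Lewis acid that could trigger Friedel–Crafts self-alkylation.

Step 5
Reactants: 6 1-(benzyloxy)-4-[2-(benzyloxy)benzyl]-2-(chloromethyl)benzene, 3 [2-(benzyloxy)-5-(4,4,5,5-tetramethyl-1,3,2-dioxaborolan-2-yl)phenyl]methanol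
Product: 7 [2-(benzyloxy)-5-{2-(benzyloxy)-5-[2-(benzyloxy)benzyl]benzyl}phenyl]methanol (TRI–OH)
Conditions: Pd(OAc)2 (2 mol %), SPhos (4 mol %), K3PO4, toluene/H2O, 80 °C
Reagents that add atoms: none
Why: A second Suzuki–Miyaura benzyl–aryl coupling of the same type as step 3 should add the third arene with the same ortho-CH2/para-C linkage.

Step 6
Reactants: 7 [2-(benzyloxy)-5-{2-(benzyloxy)-5-[2-(benzyloxy)benzyl]benzyl}phenyl]methanol
Product: 8 1-(benzyloxy)-4-{2-(benzyloxy)-5-[2-(benzyloxy)benzyl]benzyl}-2-(chloromethyl)benzene (TRI–Cl)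
Conditions: SOCl2, DMF (cat.), CH2Cl2, 0 °C
Reagents that add atoms: thionyl chloride, O=S(Cl)Cl
Why: The same deoxychlorination as in step 4 should give the benzylic chloride needed for zinc insertion.

Step 7
Reactants: 9 5-fluorobenzene-1,3-diol
Product: 10 1,3-bis(benzyloxy)-5-fluorobenzene
Conditions: BnBr, K2CO3, DMF, 60 °C
Reagents that add atoms: benzyl bromide, BrCc1ccccc1
Why: Williamson etherification of both phenols should be straightforward.

Step 8
Reactants: 10 1,3-bis(benzyloxy)-5-fluorobenzene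
Product: 11 1,5-bis(benzyloxy)-2,4-dibromo-3-fluorobenzene
Conditions: NBS (2.05 equiv), MeCN, 0 °C to rt
Reagents that add atoms: N-bromosuccinimide, O=C1CCC(=O)N1Br
Why: Electrophilic aromatic bromination of a resorcinol diether goes to the two equivalent carbons that are ortho to one and para to the other benzyloxy group (here the two carbons flanking fluorine), while the crowded carbon between the two ether groups reacts last.

Step 9
Reactants: 11 1,5-bis(benzyloxy)-2,4-dibromo-3-fluorobenzene
Product: 12 1,3-bis(benzyloxy)-4,6-dibromo-5-fluoro-2-iodobenzene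
Conditions: NIS, TFA (0.3 equiv), MeCN, rt to 40 °C
Reagents that add atoms: N-iodosuccinimide, O=C1CCC(=O)N1I
Why: Acid-activated electrophilic iodination should take the only remaining ring position, which is activated by two ortho benzyloxy groups, so the regiochemistry is unambiguous.

Step 10
Reactants: 12 1,3-bis(benzyloxy)-4,6-dibromo-5-fluoro-2-iodobenzene, 4 2-(benzyloxy)benzyl chloride
Product: 14 1,3-bis(benzyloxy)-2-[2-(benzyloxy)benzyl]-4,6-dibromo-5-fluorobenzene, via 2-(benzyloxy)benzylzinc chloride 13 (not isolated)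
Conditions: 4, Zn dust, LiCl, THF, 25 °C; then 12, Pd(PPh3)4 (5 mol %), THF, 50 °C
Reagents that add atoms: none
Why: In this Negishi coupling, oxidative addition of zerovalent palladium into C–I is much faster than into the two C–Br bonds, so only the iodide should be benzylated, placing the BOB arm at the future C6.

Step 11
Reactants: 14 1,3-bis(benzyloxy)-2-[2-(benzyloxy)benzyl]-4,6-dibromo-5-fluorobenzene
Product: 16 2,4-bis(benzyloxy)-3-[2-(benzyloxy)benzyl]-5-bromo-6-fluorobenzaldehyde, via aryllithium 15 (not isolated)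
Conditions: n-BuLi (1.0 equiv), THF, −78 °C; DMF, −78 °C to rt; aq. NH4Cl
Reagents that add atoms: N,N-dimethylformamide, CN(C)C=O
Why: Bromine–lithium exchange on a dibromide whose two bromines are equivalent by symmetry should give a single aryllithium, which is stable towards loss of LiF at −78 °C and is formylated by DMF at the future C4a.

Step 12
Reactants: 16 2,4-bis(benzyloxy)-3-[2-(benzyloxy)benzyl]-5-bromo-6-fluorobenzaldehyde
Product: 17 2-{2,4-bis(benzyloxy)-3-[2-(benzyloxy)benzyl]-5-bromo-6-fluorophenyl}-1,3-dithiane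
Conditions: HS(CH2)3SH, I2 (10 mol %), CH2Cl2, rt
Reagents that add atoms: propane-1,3-dithiol, SCCCS
Why: Iodine-catalysed dithioacetalisation should turn the aldehyde into a Corey–Seebach acyl-anion precursor under conditions too mild to cleave benzyl ethers, and it also protects the carbonyl from the benzylzinc reagent of step 13.

Step 13
Reactants: 17 2-{2,4-bis(benzyloxy)-3-[2-(benzyloxy)benzyl]-5-bromo-6-fluorophenyl}-1,3-dithiane, 8 TRI–Cl
Product: 19 2-{2,4-bis(benzyloxy)-3-BOB-6-fluoro-5-TRI-phenyl}-1,3-dithiane, via TRI–zinc chloride 18 (not isolated)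
Conditions: 8, Zn dust, LiCl, THF, 25 °C; then 17, Pd(OAc)2 (3 mol %), SPhos (6 mol %), THF, 50 °C
Reagents that add atoms: none
Why: A Negishi coupling with an electron-rich bulky biarylphosphine should engage the aryl bromide flanked by fluorine and benzyloxy and join the three-arene arm at the future C8, with the dithiane tolerated because no base is present.

Step 14
Reactants: 19 2-{2,4-bis(benzyloxy)-3-BOB-6-fluoro-5-TRI-phenyl}-1,3-dithiane, 20 (R)-styrene oxide
Product: 23 (2S)-5,7-bis(benzyloxy)-6-BOB-8-TRI-2-phenylspiro[chromane-4,2'-[1,3]dithiane], via 2-lithio-1,3-dithiane 21 (not isolated), via open-chain lithium alkoxide 22 (not isolated)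
Conditions: n-BuLi (1.05 equiv), THF, −78 to −30 °C; 20 (1.1 equiv), −30 to 0 °C; then KOt-Bu, DMPU, 65 °C
Reagents that add atoms: none
Why: Proposed new method: n-BuLi should remove the dithiane C–H of 19 (the most acidic site, with lithium held by the flanking F and OBn) to give the masked acyl anion 21, a reversed-polarity C4 that opens (R)-styrene oxide by SN2 attack at its unsubstituted carbon (C3–C4 bond), and the freed benzylic alkoxide 22, once exchanged to potassium in DMPU, displaces the fluoride on C8a by addition–elimination (O1–C8a bond); the closest known reaction types are the Corey–Seebach alkylation of 2-aryl-2-lithio-1,3-dithianes with epoxides and the alkoxide SNAr closure of 1-aryl-3-(2-fluorophenyl)propan-1-ols to flavans, merged here into one [3+3] annulation. Ring C closes as a six-membered ring by 6-exo-trig attack of oxygen on the arene carbon (Meisenheimer-type addition, loss of fluoride), helped by the gem-disubstituent effect of the quaternary dithiane carbon. The only stereocentre, C2, is carried in from the epoxide, whose C–O bond is never broken, so the spatial arrangement is retained and the (R) epoxide gives the (2S) chromane (the descriptor changes only because the CIP ranking of CH2 and phenyl is reversed). The step needs regioselective epoxide opening at CH2, which the bulk of the tertiary dithianyl anion should secure, and displacement at C8a only, which is the single carbon bearing a nucleofuge and lies meta to both benzyloxy groups (C5, C7), so that these donors sit on nodal positions of the Meisenheimer complex and do not deactivate it. Because C4 stays a dithioketal, the open intermediate cannot undergo retro-aldol cleavage and the product cannot ring-open by enolisation, so the configuration should not erode under the basic conditions.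

Step 15
Reactants: 23 (2S)-5,7-bis(benzyloxy)-6-BOB-8-TRI-2-phenylspiro[chromane-4,2'-[1,3]dithiane]
Product: 24 (2S)-5,7-bis(benzyloxy)-6-BOB-8-TRI-2-phenylchroman-4-one
Conditions: MeI, CaCO3, MeCN/H2O (9:1), 45 °C
Reagents that add atoms: water, O
Why: S-Methylation turns the dithioketal into a leaving group, and the thionium ion, stabilised by the benzyloxy groups ortho and para to C4a, is trapped by water under buffered neutral conditions that should leave C2 untouched.

Step 16
Reactants: 24 (2S)-5,7-bis(benzyloxy)-6-BOB-8-TRI-2-phenylchroman-4-one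
Product: 25 sarmentosumin A
Conditions: H2 (1 atm), Pd/C (10 wt % palladium on carbon), EtOAc/MeOH, rt
Reagents that add atoms: none
Why: Catalytic hydrogenolysis should cleave the six aryl benzyl ethers while the diarylmethane C–C bonds are inert, and the neutral medium avoids the base-induced retro-oxa-Michael opening that racemises flavanones.

**Compound list**

1 | 2-(benzyloxy)-5-bromobenzaldehyde | O=Cc1cc(Br)ccc1OCc1ccccc1 | starting material
2 | [2-(benzyloxy)-5-bromophenyl]methanol | OCc1cc(Br)ccc1OCc1ccccc1 | intermediate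
3 | [2-(benzyloxy)-5-(4,4,5,5-tetramethyl-1,3,2-dioxaborolan-2-yl)phenyl]methanol | OCc1cc(B2OC(C)(C)C(C)(C)O2)ccc1OCc1ccccc1 | intermediate
4 | 2-(benzyloxy)benzyl chloride, 1-(benzyloxy)-2-(chloromethyl)benzene | ClCc1ccccc1OCc1ccccc1 | starting material
5 | {2-(benzyloxy)-5-[2-(benzyloxy)benzyl]phenyl}methanol | OCc1cc(Cc2ccccc2OCc2ccccc2)ccc1OCc1ccccc1 | intermediate
6 | 1-(benzyloxy)-4-[2-(benzyloxy)benzyl]-2-(chloromethyl)benzene | ClCc1cc(Cc2ccccc2OCc2ccccc2)ccc1OCc1ccccc1 | intermediate
7 | [2-(benzyloxy)-5-{2-(benzyloxy)-5-[2-(benzyloxy)benzyl]benzyl}phenyl]methanol (TRI–OH) | OCc1cc(Cc2cc(Cc3ccccc3OCc3ccccc3)ccc2OCc2ccccc2)ccc1OCc1ccccc1 | intermediate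
8 | 1-(benzyloxy)-4-{2-(benzyloxy)-5-[2-(benzyloxy)benzyl]benzyl}-2-(chloromethyl)benzene (TRI–Cl) | ClCc1cc(Cc2cc(Cc3ccccc3OCc3ccccc3)ccc2OCc2ccccc2)ccc1OCc1ccccc1 | intermediate
9 | 5-fluorobenzene-1,3-diol | Oc1cc(O)cc(F)c1 | starting material
10 | 1,3-bis(benzyloxy)-5-fluorobenzene | Fc1cc(OCc2ccccc2)cc(OCc2ccccc2)c1 | intermediate
11 | 1,5-bis(benzyloxy)-2,4-dibromo-3-fluorobenzene | Fc1c(Br)c(OCc2ccccc2)cc(OCc2ccccc2)c1Br | intermediate
12 | 1,3-bis(benzyloxy)-4,6-dibromo-5-fluoro-2-iodobenzene | Fc1c(Br)c(OCc2ccccc2)c(I)c(OCc2ccccc2)c1Br | intermediate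
13 | 2-(benzyloxy)benzylzinc chloride | Cl[Zn]Cc1ccccc1OCc1ccccc1 | intermediate
14 | 1,3-bis(benzyloxy)-2-[2-(benzyloxy)benzyl]-4,6-dibromo-5-fluorobenzene | Fc1c(Br)c(OCc2ccccc2)c(Cc2ccccc2OCc2ccccc2)c(OCc2ccccc2)c1Br | intermediate
15 | {2,4-bis(benzyloxy)-3-[2-(benzyloxy)benzyl]-5-bromo-6-fluorophenyl}lithium | [Li]c1c(F)c(Br)c(OCc2ccccc2)c(Cc2ccccc2OCc2ccccc2)c1OCc1ccccc1 | intermediate
16 | 2,4-bis(benzyloxy)-3-[2-(benzyloxy)benzyl]-5-bromo-6-fluorobenzaldehyde | O=Cc1c(F)c(Br)c(OCc2ccccc2)c(Cc2ccccc2OCc2ccccc2)c1OCc1ccccc1 | intermediate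
17 | 2-{2,4-bis(benzyloxy)-3-[2-(benzyloxy)benzyl]-5-bromo-6-fluorophenyl}-1,3-dithiane | C1CSC(SC1)c1c(F)c(Br)c(OCc2ccccc2)c(Cc2ccccc2OCc2ccccc2)c1OCc1ccccc1 | intermediate
18 | (2-(benzyloxy)-5-{2-(benzyloxy)-5-[2-(benzyloxy)benzyl]benzyl}benzyl)zinc chloride (TRI–zinc chloride) | Cl[Zn]Cc1cc(Cc2cc(Cc3ccccc3OCc3ccccc3)ccc2OCc2ccccc2)ccc1OCc1ccccc1 | intermediate
19 | 2-{2,4-bis(benzyloxy)-3-[2-(benzyloxy)benzyl]-5-(2-(benzyloxy)-5-{2-(benzyloxy)-5-[2-(benzyloxy)benzyl]benzyl}benzyl)-6-fluorophenyl}-1,3-dithiane | C1CSC(SC1)c1c(F)c(Cc2cc(Cc3cc(Cc4ccccc4OCc4ccccc4)ccc3OCc3ccccc3)ccc2OCc2ccccc2)c(OCc2ccccc2)c(Cc2ccccc2OCc2ccccc2)c1OCc1ccccc1 | intermediate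
20 | (R)-styrene oxide, (2R)-2-phenyloxirane | C1[C@H](O1)c1ccccc1 | starting material
21 | 2-lithio derivative of 19 (lithium on the dithiane C2) | [Li]C1(SCCCS1)c1c(F)c(Cc2cc(Cc3cc(Cc4ccccc4OCc4ccccc4)ccc3OCc3ccccc3)ccc2OCc2ccccc2)c(OCc2ccccc2)c(Cc2ccccc2OCc2ccccc2)c1OCc1ccccc1 | intermediate
22 | lithium (1S)-2-[2-(aryl)-1,3-dithian-2-yl]-1-phenylethoxide (aryl as in 19) | C1CSC(SC1)(C[C@@H](c1ccccc1)O[Li])c1c(F)c(Cc2cc(Cc3cc(Cc4ccccc4OCc4ccccc4)ccc3OCc3ccccc3)ccc2OCc2ccccc2)c(OCc2ccccc2)c(Cc2ccccc2OCc2ccccc2)c1OCc1ccccc1 | intermediate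
23 | (2S)-5,7-bis(benzyloxy)-6-[2-(benzyloxy)benzyl]-8-(2-(benzyloxy)-5-{2-(benzyloxy)-5-[2-(benzyloxy)benzyl]benzyl}benzyl)-2-phenylspiro[chromane-4,2'-[1,3]dithiane] | C1CSC2(SC1)C[C@@H](c1ccccc1)Oc1c(Cc3cc(Cc4cc(Cc5ccccc5OCc5ccccc5)ccc4OCc4ccccc4)ccc3OCc3ccccc3)c(OCc3ccccc3)c(Cc3ccccc3OCc3ccccc3)c(OCc3ccccc3)c12 | intermediate
24 | (2S)-5,7-bis(benzyloxy)-6-[2-(benzyloxy)benzyl]-8-(2-(benzyloxy)-5-{2-(benzyloxy)-5-[2-(benzyloxy)benzyl]benzyl}benzyl)-2-phenylchroman-4-one (hexa-O-benzylsarmentosumin A) | O=C1C[C@@H](c2ccccc2)Oc2c(Cc3cc(Cc4cc(Cc5ccccc5OCc5ccccc5)ccc4OCc4ccccc4)ccc3OCc3ccccc3)c(OCc3ccccc3)c(Cc3ccccc3OCc3ccccc3)c(OCc3ccccc3)c21 | intermediate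
25 | sarmentosumin A, (2S)-5,7-dihydroxy-6-(2-hydroxybenzyl)-8-{2-hydroxy-5-[2-hydroxy-5-(2-hydroxybenzyl)benzyl]benzyl}-2-phenylchroman-4-one | O=C1C[C@@H](c2ccccc2)Oc2c(Cc3cc(Cc4cc(Cc5ccccc5O)ccc4O)ccc3O)c(O)c(Cc3ccccc3O)c(O)c21 | target

**Step count and risks**

Total step count: 16. Longest linear sequence: 10 steps (steps 7–16 from 9; the side-chain branch, steps 1–6 then 13–16 from 1, is equally long).

Steps most likely to fail:

1. Step 14 (Proposed new method). The ring closure may stall at the open-chain alkoxide because fluoride displacement on the crowded arene, which has no acceptor, is slow, and on prolonged heating with base the benzylic ether and diarylmethane positions may be deprotonated instead. The fallback sets out from 19 and uses known chemistry only. Lithiation and opening of (R)-styrene oxide are run as before but quenched with aq. NH4Cl at 0 °C, which should give the open-chain alcohol (1S)-2-[2-(aryl)-1,3-dithian-2-yl]-1-phenylethan-1-ol F1. Hydrolysis of its dithiane (MeI, CaCO3, aq. MeCN) should give the β-hydroxy ketone (3S)-1-(aryl)-3-hydroxy-3-phenylpropan-1-one F2, in which fluorine is now ortho to an aryl ketone. A carbonyl-activated intramolecular SNAr under mild carbonate conditions (K2CO3, DMF, rt, kept mild to outrun retro-aldol cleavage) should then close ring C, and the route is rejoined at 24.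

2. Step 13. Zinc insertion into the large electron-rich benzylic chloride may be diverted into Wurtz-type homocoupling, and oxidative addition at the bromide flanked by fluorine and benzyloxy may be slow, so that both advanced partners are consumed unproductively. The fallback sets out from 14 (with 8) and reverses the polarity of the coupling. Br/Li exchange on 14 (n-BuLi, THF, −78 °C) gives the aryllithium 15, which is transmetalated with ZnCl2 to {2,4-bis(benzyloxy)-3-BOB-5-bromo-6-fluorophenyl}zinc chloride F3 (not isolated). Pd(OAc)2/SPhos-catalysed coupling of this arylzinc with the benzylic chloride 8 should give 1,3-bis(benzyloxy)-2-BOB-4-bromo-5-fluoro-6-TRI-benzene F4. A second Br/Li exchange gives {2,4-bis(benzyloxy)-3-BOB-6-fluoro-5-TRI-phenyl}lithium F5 (not isolated), which DMF formylates to 2,4-bis(benzyloxy)-3-BOB-6-fluoro-5-TRI-benzaldehyde F6. Dithioacetalisation as in step 12 rejoins the route at 19.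

3. Step 16. Over-reduction may compete, by hydrogenolysis of the benzylic C2–O1 bond of ring C or reduction of the C4 ketone while the hindered benzyl ethers at C5 and C7 are still being cleaved, and traces of sulfur from step 15 may slow the catalyst. The fallback sets out from 24 and is non-reductive: BCl3 with pentamethylbenzene as benzyl-cation scavenger in CH2Cl2 at −78 °C should remove all six benzyl groups and arrive directly at 25. Compounds made on the way that the list does not hold: none F0.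

**Further compounds**

F1 | step 14 | (1S)-2-[2-{2,4-bis(benzyloxy)-3-[2-(benzyloxy)benzyl]-5-(2-(benzyloxy)-5-{2-(benzyloxy)-5-[2-(benzyloxy)benzyl]benzyl}benzyl)-6-fluorophenyl}-1,3-dithian-2-yl]-1-phenylethan-1-ol | C1CSC(SC1)(C[C@@H](c1ccccc1)O)c1c(F)c(Cc2cc(Cc3cc(Cc4ccccc4OCc4ccccc4)ccc3OCc3ccccc3)ccc2OCc2ccccc2)c(OCc2ccccc2)c(Cc2ccccc2OCc2ccccc2)c1OCc1ccccc1
F2 | step 14 | (3S)-1-{2,4-bis(benzyloxy)-3-[2-(benzyloxy)benzyl]-5-(2-(benzyloxy)-5-{2-(benzyloxy)-5-[2-(benzyloxy)benzyl]benzyl}benzyl)-6-fluorophenyl}-3-hydroxy-3-phenylpropan-1-one | O=C(C[C@@H](c1ccccc1)O)c1c(F)c(Cc2cc(Cc3cc(Cc4ccccc4OCc4ccccc4)ccc3OCc3ccccc3)ccc2OCc2ccccc2)c(OCc2ccccc2)c(Cc2ccccc2OCc2ccccc2)c1OCc1ccccc1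
F3 | step 13 | {2,4-bis(benzyloxy)-3-[2-(benzyloxy)benzyl]-5-bromo-6-fluorophenyl}zinc chloride | Cl[Zn]c1c(F)c(Br)c(OCc2ccccc2)c(Cc2ccccc2OCc2ccccc2)c1OCc1ccccc1
F4 | step 13 | 1,3-bis(benzyloxy)-2-[2-(benzyloxy)benzyl]-4-bromo-5-fluoro-6-(2-(benzyloxy)-5-{2-(benzyloxy)-5-[2-(benzyloxy)benzyl]benzyl}benzyl)benzene | Fc1c(Br)c(OCc2ccccc2)c(Cc2ccccc2OCc2ccccc2)c(OCc2ccccc2)c1Cc1cc(Cc2cc(Cc3ccccc3OCc3ccccc3)ccc2OCc2ccccc2)ccc1OCc1ccccc1
F5 | step 13 | {2,4-bis(benzyloxy)-3-[2-(benzyloxy)benzyl]-5-(2-(benzyloxy)-5-{2-(benzyloxy)-5-[2-(benzyloxy)benzyl]benzyl}benzyl)-6-fluorophenyl}lithium | [Li]c1c(F)c(Cc2cc(Cc3cc(Cc4ccccc4OCc4ccccc4)ccc3OCc3ccccc3)ccc2OCc2ccccc2)c(OCc2ccccc2)c(Cc2ccccc2OCc2ccccc2)c1OCc1ccccc1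
F6 | step 13 | 2,4-bis(benzyloxy)-3-[2-(benzyloxy)benzyl]-5-(2-(benzyloxy)-5-{2-(benzyloxy)-5-[2-(benzyloxy)benzyl]benzyl}benzyl)-6-fluorobenzaldehyde | O=Cc1c(F)c(Cc2cc(Cc3cc(Cc4ccccc4OCc4ccccc4)ccc3OCc3ccccc3)ccc2OCc2ccccc2)c(OCc2ccccc2)c(Cc2ccccc2OCc2ccccc2)c1OCc1ccccc1
F0 | step 16 | none | none
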